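Ring locants: C1 carbinol, C2 CH, C3 quaternary carbon, C4 CHBr. The equatorial neopentyl C4–Br next to C3 is normally made by Br+-triggered closure of C2–C3. Here bromine rides in as a vinyl bromide and the ring is closed at the unhindered C5–C6 bond: an α-keto radical adds 6-endo to a 1-bromovinyl group, and the ring α-bromo radical then takes up H anti to the axial C3 methyl, which sets C4 without Br+ or SN2. The precursor is an acyclic bromomethyl ketone whose C2/C3 pair comes from an enantioselective Ireland–Claisen rearrangement in which the ester oxygen holds the place of C6. The homoprenyl olefin is unveiled last.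

Key step: step 10

Assumption 1: (S)-(+)-linalool is bought (or enriched) in high enantiomeric purity; it supplies the side-chain carbinol C3′ unchanged.
Assumption 2: the (S,S)-boron controller is taken to give the (2S,3S)-acid; if the sense of induction is the opposite, the equally available (R,R)-controller is used.
TBS = tert-butyldimethylsilyl.

Step 1
Reactants: 1 (3-bromopropoxy)(tert-butyl)dimethylsilane; 2 methyl but-2-ynoate
Product: 5 methyl (Z)-2-bromo-6-(TBS-oxy)-3-methylhex-2-enoate, via Grignard reagent 3 (not isolated), via alkenylcopper 4 (not isolated)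
Conditions: Mg, THF; CuBr·SMe2, THF–Me2S, −45 °C; 2, −78 °C; NBS, −78 → −20 °C
Reagents that add atoms: N-bromosuccinimide, O=C1CCC(=O)N1Br
Why: Conjugate syn-carbocupration of the ynoate puts the new arm cis to copper and halogenolysis of the alkenylcopper at −78 °C goes with retention, so Br ends up cis to the arm and CH3 cis to the ester (Z), the geometry that the later chair transition state needs.

Step 2
Reactants: 5 methyl (Z)-2-bromo-6-(TBS-oxy)-3-methylhex-2-enoate
Product: 6 (Z)-2-bromo-6-(TBS-oxy)-3-methylhex-2-en-1-ol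
Conditions: DIBAL-H (2.2 equiv.), CH2Cl2, −78 → 0 °C; Rochelle salt
Reagents that add atoms: none
Why: DIBAL-H 1,2-reduction of an enoate to the allylic alcohol leaves the vinylic bromide, the olefin geometry and the silyl ether untouched.

Step 3
Reactants: 7 (S)-(+)-linalool
Product: 8 (S)-linalool TBS ether
Conditions: TBSOTf, 2,6-lutidine, CH2Cl2, 0 °C
Reagents that add atoms: tert-butyldimethylsilyl triflate, CC(C)(C)[Si](C)(C)OS(=O)(=O)C(F)(F)F
Why: Silyl triflate silylation is the standard way to protect a hindered tertiary allylic alcohol without ionising it, and the bought C3′ stereocentre is not touched.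

Step 4
Reactants: 8 (S)-linalool TBS ether
Product: 9 (S)-4-(TBS-oxy)-4-methylhex-5-en-1-ol
Conditions: O3 (1 equiv., Sudan III end point), CH2Cl2–MeOH, −78 °C; NaBH4, −78 → 0 °C
Reagents that add atoms: ozone, [O-][O+]=O
Why: Ozone attacks the electron-rich trisubstituted olefin much faster than the hindered monosubstituted vinyl group, and the reductive work-up (ozonolysis–borohydride) gives the primary alcohol directly.

Step 5
Reactants: 9 (S)-4-(TBS-oxy)-4-methylhex-5-en-1-ol
Product: 10 (S)-tert-butyl[(6-iodo-3-methylhex-1-en-3-yl)oxy]dimethylsilane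
Conditions: I2, PPh3, imidazole, CH2Cl2, 0 °C
Reagents that add atoms: iodine, II
Why: Appel-type iodination converts only the primary alcohol under buffered, essentially neutral conditions.

Step 6
Reactants: 10 (S)-tert-butyl[(6-iodo-3-methylhex-1-en-3-yl)oxy]dimethylsilane
Product: 12 (S)-5-(TBS-oxy)-5-methylhept-6-enoic acid, via organolithium 11 (not isolated)
Conditions: t-BuLi (2.1 equiv.), Et2O–pentane, −78 °C; CO2, −78 °C; dil. HCl to pH 4
Reagents that add atoms: carbon dioxide, O=C=O
Why: Lithium–iodine exchange followed by carboxylation adds the future C1, and at −78 °C the 5-hexenyllithium does not yet undergo 5-exo carbolithiation onto the vinyl group.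

Step 7
Reactants: 6 (Z)-2-bromo-6-(TBS-oxy)-3-methylhex-2-en-1-ol; 12 (S)-5-(TBS-oxy)-5-methylhept-6-enoic acid
Product: 13 (Z)-2-bromo-6-(TBS-oxy)-3-methylhex-2-en-1-yl (S)-5-(TBS-oxy)-5-methylhept-6-enoate
Conditions: EDC·HCl, DMAP, CH2Cl2, rt
Reagents that add atoms: none
Why: Steglich-type carbodiimide esterification joins the two halves under neutral conditions that touch neither the vinylic bromide nor the silyl ethers.

Step 8
Reactants: 13 (Z)-2-bromo-6-(TBS-oxy)-3-methylhex-2-en-1-yl (S)-5-(TBS-oxy)-5-methylhept-6-enoate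
Product: 15 (2S,3S)-4-bromo-3-[3-(TBS-oxy)propyl]-2-[(3S)-3-(TBS-oxy)-3-methylpent-4-en-1-yl]-3-methylpent-4-enoic acid, via boron ketene acetal 14 (not isolated)
Conditions: (S,S)-2-bromo-1,3-bis[3,5-bis(trifluoromethyl)phenylsulfonyl]-4,5-diphenyl-1,3,2-diazaborolidine (1.2 equiv.), i-Pr2NEt, CH2Cl2, −78 °C; then −20 °C → rt; aqueous work-up
Reagents that add atoms: none
Why: Enantioselective boron-mediated Ireland–Claisen rearrangement: the Z(O)-boron ketene acetal and the (Z)-bromoalkene react through a chair in which the C2 chain and the C3 propyl arm are equatorial and the C3 methyl is axial, which fixes the relative C2/C3 configuration, while the C2-symmetric sulfonamide controller on boron selects one enantiomeric chair and so the absolute (2S,3S) sense.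

Step 9
Reactants: 15 (2S,3S)-4-bromo-3-[3-(TBS-oxy)propyl]-2-[(3S)-3-(TBS-oxy)-3-methylpent-4-en-1-yl]-3-methylpent-4-enoic acid
Product: 18 (3S,4S)-1,5-dibromo-4-[3-(TBS-oxy)propyl]-3-[(3S)-3-(TBS-oxy)-3-methylpent-4-en-1-yl]-4-methylhex-5-en-2-one, via acid chloride 16 (not isolated), via diazoketone 17 (not isolated)
Conditions: 1-chloro-N,N,2-trimethylpropenylamine, CH2Cl2, 0 °C; CH2N2 (excess), Et2O, 0 °C; 48% aq. HBr (1.0 equiv.), Et2O, −20 °C
Reagents that add atoms: diazomethane, C=[N+]=[N-]; hydrogen bromide, Br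
Why: Arndt–Eistert-type acylation of diazomethane and hydrobromination of the diazoketone add the future C6 as an activated CH2Br, and the base-free chloroenamine activation avoids ketene formation and thus epimerisation at C2.

Step 10
Reactants: 18 (3S,4S)-1,5-dibromo-4-[3-(TBS-oxy)propyl]-3-[(3S)-3-(TBS-oxy)-3-methylpent-4-en-1-yl]-4-methylhex-5-en-2-one
Product: 19 (2S,3S,4S)-4-bromo-3-[3-(TBS-oxy)propyl]-2-[(3S)-3-(TBS-oxy)-3-methylpent-4-en-1-yl]-3-methylcyclohexan-1-one
Conditions: (TMS)3SiH (1.05 equiv.) and AIBN (0.2 equiv.) by syringe pump over 8 h, PhH (5 mM), 80 °C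
Reagents that add atoms: none
Why: Proposed new method: the silyl radical abstracts bromine from the activated CH2Br of 18 (far faster than from a vinylic or an unactivated secondary C–Br), the α-keto radical adds to the terminal CH2 of the 1-bromovinyl group, and the ring α-bromo radical is quenched by the silane, which carries the chain. The closest known reaction types are the reductive and atom-transfer cyclisations of α-halo ketones, in which a carbonyl group inside the forming ring favours 6-endo closure, and the hydrogen-atom-transfer reduction of alkenyl bromides to alkyl bromides through the same kind of α-bromo radical. The cyclohexanone closes 6-endo-trig (C5–C6 bond); 5-exo attack is shut off because the inner alkene carbon carries Br and the quaternary C3. The new C4 centre is controlled by the ring: with the C2 chain and the C3 propyl arm equatorial the C3 methyl is axial, so the bulky silane delivers H along the axial trajectory anti to this methyl and Br ends up equatorial, cis to the methyl. The step needs chemoselectivity for one of three C–Br bonds and a slow H donor, which are secured by the rate gap in halogen abstraction, by one equivalent of silane and by syringe-pump addition; the arm at C3 carries no olefin, so the C4 radical has no 5-exo escape.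

Step 11
Reactants: 19 (2S,3S,4S)-4-bromo-3-[3-(TBS-oxy)propyl]-2-[(3S)-3-(TBS-oxy)-3-methylpent-4-en-1-yl]-3-methylcyclohexan-1-one
Product: 20 (1R,2S,3S,4S)-4-bromo-3-[3-(TBS-oxy)propyl]-2-[(3S)-3-(TBS-oxy)-3-methylpent-4-en-1-yl]-1,3-dimethylcyclohexan-1-ol
Conditions: MeMgBr, anhydrous CeCl3, THF, −78 °C
Reagents that add atoms: methylmagnesium bromide, C[Mg]Br
Why: Organocerium 1,2-addition suppresses enolisation of the γ-bromo ketone, and because the axial trajectory at C1 is blocked by the syn-axial C3 methyl the methyl group enters equatorially, which leaves the hydroxyl axial and cis to the C2 chain (1R).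

Step 12
Reactants: 20 (1R,2S,3S,4S)-4-bromo-3-[3-(TBS-oxy)propyl]-2-[(3S)-3-(TBS-oxy)-3-methylpent-4-en-1-yl]-1,3-dimethylcyclohexan-1-ol
Product: 21 (1R,2S,3S,4S)-4-bromo-2-[(3S)-3-hydroxy-3-methylpent-4-en-1-yl]-3-(3-hydroxypropyl)-1,3-dimethylcyclohexan-1-ol
Conditions: TBAF (5 equiv.), THF, rt → 45 °C
Reagents that add atoms: none
Why: Fluoride cleaves both silyl ethers, while the equatorial neopentyl bromide has no antiperiplanar hydrogen and no open backside and should therefore survive.

Step 13
Reactants: 21 (1R,2S,3S,4S)-4-bromo-2-[(3S)-3-hydroxy-3-methylpent-4-en-1-yl]-3-(3-hydroxypropyl)-1,3-dimethylcyclohexan-1-ol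
Product: 22 3-{(1S,2S,3R,6S)-6-bromo-3-hydroxy-2-[(3S)-3-hydroxy-3-methylpent-4-en-1-yl]-1,3-dimethylcyclohexyl}propanal
Conditions: TEMPO (10 mol %), PhI(OAc)2, CH2Cl2, rt
Reagents that add atoms: none
Why: Oxoammonium (TEMPO) oxidation acts only on the primary alcohol because the two tertiary alcohols cannot be oxidised.

Step 14
Reactants: 22 3-{(1S,2S,3R,6S)-6-bromo-3-hydroxy-2-[(3S)-3-hydroxy-3-methylpent-4-en-1-yl]-1,3-dimethylcyclohexyl}propanal
Product: 23 (1R,2S,3S,4S)-4-bromo-2-[(3S)-3-hydroxy-3-methylpent-4-en-1-yl]-1,3-dimethyl-3-(4-methylpent-3-en-1-yl)cyclohexan-1-ol (target, CNP0237376.1)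
Conditions: i-PrPPh3I, n-BuLi, THF, 0 °C (ylide 4 equiv.); 22, −78 °C → rt
Reagents that add atoms: isopropyltriphenylphosphonium iodide, CC(C)[P+](c1ccccc1)(c1ccccc1)c1ccccc1.[I-]
Why: Wittig olefination with the non-stabilised isopropylidene ylide converts the aldehyde into the trisubstituted homoprenyl olefin, and the excess of ylide covers the two free hydroxyl groups.

Compound list
1 | (3-bromopropoxy)(tert-butyl)dimethylsilane | BrCCCO[Si](C)(C)C(C)(C)C | starting material
2 | methyl but-2-ynoate | CC#CC(=O)OC | starting material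
3 | [3-(TBS-oxy)propyl]magnesium bromide | Br[Mg]CCCO[Si](C)(C)C(C)(C)C | intermediate
4 | α-cuprio enoate from syn-addition (arm cis to Cu) | COC(=O)/C([Cu])=C(C)/CCCO[Si](C)(C)C(C)(C)C | intermediate
5 | methyl (Z)-2-bromo-6-(TBS-oxy)-3-methylhex-2-enoate | COC(=O)/C(Br)=C(C)/CCCO[Si](C)(C)C(C)(C)C | intermediate
6 | (Z)-2-bromo-6-(TBS-oxy)-3-methylhex-2-en-1-ol | OC/C(Br)=C(C)/CCCO[Si](C)(C)C(C)(C)C | intermediate
7 | (S)-(+)-linalool | C=C[C@@](C)(O)CCC=C(C)C | starting material
8 | (S)-linalool TBS ether | C=C[C@@](C)(O[Si](C)(C)C(C)(C)C)CCC=C(C)C | intermediate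
9 | (S)-4-(TBS-oxy)-4-methylhex-5-en-1-ol | C=C[C@@](C)(O[Si](C)(C)C(C)(C)C)CCCO | intermediate
10 | (S)-tert-butyl[(6-iodo-3-methylhex-1-en-3-yl)oxy]dimethylsilane | C=C[C@@](C)(O[Si](C)(C)C(C)(C)C)CCCI | intermediate
11 | (S)-[4-(TBS-oxy)-4-methylhex-5-en-1-yl]lithium | C=C[C@@](C)(O[Si](C)(C)C(C)(C)C)CCC[Li] | intermediate
12 | (S)-5-(TBS-oxy)-5-methylhept-6-enoic acid | C=C[C@@](C)(O[Si](C)(C)C(C)(C)C)CCCC(=O)O | intermediate
13 | (Z)-2-bromo-6-(TBS-oxy)-3-methylhex-2-en-1-yl (S)-5-(TBS-oxy)-5-methylhept-6-enoate | C=C[C@@](C)(O[Si](C)(C)C(C)(C)C)CCCC(=O)OC/C(Br)=C(C)/CCCO[Si](C)(C)C(C)(C)C | intermediate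
14 | Z(O)-boron ketene acetal of 13 bearing the (S,S)-diazaborolidine | C=C[C@@](C)(O[Si](C)(C)C(C)(C)C)CC/C=C(\OB1N(S(=O)(=O)c2cc(C(F)(F)F)cc(C(F)(F)F)c2)[C@@H](c2ccccc2)[C@H](c2ccccc2)N1S(=O)(=O)c1cc(C(F)(F)F)cc(C(F)(F)F)c1)OC/C(Br)=C(C)/CCCO[Si](C)(C)C(C)(C)C | intermediate
15 | (2S,3S)-4-bromo-3-[3-(TBS-oxy)propyl]-2-[(3S)-3-(TBS-oxy)-3-methylpent-4-en-1-yl]-3-methylpent-4-enoic acid | C=C[C@@](C)(O[Si](C)(C)C(C)(C)C)CC[C@H](C(=O)O)[C@](C)(CCCO[Si](C)(C)C(C)(C)C)C(Br)=C | intermediate
16 | acid chloride of 15 | C=C[C@@](C)(O[Si](C)(C)C(C)(C)C)CC[C@H](C(=O)Cl)[C@](C)(CCCO[Si](C)(C)C(C)(C)C)C(Br)=C | intermediate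
17 | diazomethyl ketone from 16 | C=C[C@@](C)(O[Si](C)(C)C(C)(C)C)CC[C@H](C(=O)C=[N+]=[N-])[C@](C)(CCCO[Si](C)(C)C(C)(C)C)C(Br)=C | intermediate
18 | (3S,4S)-1,5-dibromo-4-[3-(TBS-oxy)propyl]-3-[(3S)-3-(TBS-oxy)-3-methylpent-4-en-1-yl]-4-methylhex-5-en-2-one | C=C[C@@](C)(O[Si](C)(C)C(C)(C)C)CC[C@H](C(=O)CBr)[C@](C)(CCCO[Si](C)(C)C(C)(C)C)C(Br)=C | intermediate
19 | (2S,3S,4S)-4-bromo-3-[3-(TBS-oxy)propyl]-2-[(3S)-3-(TBS-oxy)-3-methylpent-4-en-1-yl]-3-methylcyclohexan-1-one | C=C[C@@](C)(O[Si](C)(C)C(C)(C)C)CC[C@H]1[C@](C)(CCCO[Si](C)(C)C(C)(C)C)[C@@H](Br)CCC1=O | intermediate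
20 | (1R,2S,3S,4S)-4-bromo-3-[3-(TBS-oxy)propyl]-2-[(3S)-3-(TBS-oxy)-3-methylpent-4-en-1-yl]-1,3-dimethylcyclohexan-1-ol | C=C[C@@](C)(O[Si](C)(C)C(C)(C)C)CC[C@H]1[C@](C)(CCCO[Si](C)(C)C(C)(C)C)[C@@H](Br)CC[C@@]1(C)O | intermediate
21 | (1R,2S,3S,4S)-4-bromo-2-[(3S)-3-hydroxy-3-methylpent-4-en-1-yl]-3-(3-hydroxypropyl)-1,3-dimethylcyclohexan-1-ol | C=C[C@@](C)(O)CC[C@H]1[C@](C)(CCCO)[C@@H](Br)CC[C@@]1(C)O | intermediate
22 | 3-{(1S,2S,3R,6S)-6-bromo-3-hydroxy-2-[(3S)-3-hydroxy-3-methylpent-4-en-1-yl]-1,3-dimethylcyclohexyl}propanal | C=C[C@@](C)(O)CC[C@H]1[C@](C)(CCC=O)[C@@H](Br)CC[C@@]1(C)O | intermediate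
23 | (1R,2S,3S,4S)-4-bromo-2-[(3S)-3-hydroxy-3-methylpent-4-en-1-yl]-1,3-dimethyl-3-(4-methylpent-3-en-1-yl)cyclohexan-1-ol | C=C[C@@](C)(O)CC[C@H]1[C@](C)(CCC=C(C)C)[C@@H](Br)CC[C@@]1(C)O | target

Total step count: 14. Longest linear sequence: 12 steps (steps 3–14, from (S)-linalool).

Steps most likely to fail

1. Step 10 (proposed new method). The α-keto radical may be reduced before the slow 6-endo closure. The ring C–Br may be over-reduced near the end of the addition. H delivery to the C4 radical may be poorly face-selective.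
   - This fallback separates ring closure from H delivery and uses established reaction types.
   - It sets out from 18. Finkelstein exchange (NaI, acetone) gives the iodomethyl ketone F1.
   - Iodine-atom-transfer cyclisation (Et3B/air or hexabutylditin, hν) uses fast iodine abstraction as the only chain transfer, so premature reduction cannot occur. It gives the 4-bromo-4-iodocyclohexanone F2.
   - One equivalent of (TMS)3SiH at low temperature then removes only the much weaker C–I bond. The same α-bromo radical is quenched from the face anti to the axial methyl, and the route is rejoined at 19.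

2. Step 8. Rearrangement at the fully substituted bromoalkene terminus may be so slow that the boron enolate decays. Control of enolate geometry or of the enantiomeric chair may be incomplete. The Lewis-acidic boron bromide may cost the tertiary allylic silyl ether.
   - This fallback gives up reagent control and sets out from 13.
   - Classical Ireland–Claisen conditions (KHMDS, TBSCl, THF–DMPU, −78 °C → rt) give the Z(O)-silyl ketene acetal F3.
   - F3 rearranges through the same chair to the silyl ester F4 and its ring-antipodal diastereomer, the silyl ester F5.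
   - Mild hydrolysis gives 15 and the (2R,3R)-acid F6. These are diastereomers because C3′ is fixed, so they can be separated by chromatography or as amine salts.
   - Half of the material is lost, and the route is rejoined at 15.

3. Step 11. The hindered γ-bromo ketone may be enolised, after which internal displacement of bromide would close a cyclopropane; alternatively, the carbonyl may simply convert poorly.
   - This fallback replaces the carbon nucleophile by a methylene transfer and a hydride, and sets out from 19.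
   - Corey–Chaykovsky reaction with dimethyloxosulfonium methylide forms the new C–C bond equatorially under reversible addition and gives the spiro-epoxide F7.
   - LiEt3BH at 0 °C opens F7 at the CH2 terminus, much faster than it can attack the neopentyl bromide, and the route is rejoined at 20.

Further compounds
F1 | step 10 | (3S,4S)-5-bromo-1-iodo-4-[3-(TBS-oxy)propyl]-3-[(3S)-3-(TBS-oxy)-3-methylpent-4-en-1-yl]-4-methylhex-5-en-2-one | C=C[C@@](C)(O[Si](C)(C)C(C)(C)C)CC[C@H](C(=O)CI)[C@](C)(CCCO[Si](C)(C)C(C)(C)C)C(Br)=C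
F2 | step 10 | 4-bromo-4-iodo analogue of 19 (C4 epimers) | C=C[C@@](C)(O[Si](C)(C)C(C)(C)C)CC[C@H]1[C@](C)(CCCO[Si](C)(C)C(C)(C)C)C(Br)(I)CCC1=O
F3 | step 8 | Z(O)-TBS ketene acetal of 13 | C=C[C@@](C)(O[Si](C)(C)C(C)(C)C)CC/C=C(\O[Si](C)(C)C(C)(C)C)OC/C(Br)=C(C)/CCCO[Si](C)(C)C(C)(C)C
F4 | step 8 | TBS ester of 15 | C=C[C@@](C)(O[Si](C)(C)C(C)(C)C)CC[C@H](C(=O)O[Si](C)(C)C(C)(C)C)[C@](C)(CCCO[Si](C)(C)C(C)(C)C)C(Br)=C
F5 | step 8 | TBS ester of the (2R,3R)-diastereomer | C=C[C@@](C)(O[Si](C)(C)C(C)(C)C)CC[C@@H](C(=O)O[Si](C)(C)C(C)(C)C)[C@@](C)(CCCO[Si](C)(C)C(C)(C)C)C(Br)=C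
F6 | step 8 | (2R,3R)-diastereomer of acid 15 | C=C[C@@](C)(O[Si](C)(C)C(C)(C)C)CC[C@@H](C(=O)O)[C@@](C)(CCCO[Si](C)(C)C(C)(C)C)C(Br)=C
F7 | step 11 | spiro-epoxide of 19 (CH2 equatorial, O axial) | C=C[C@@](C)(O[Si](C)(C)C(C)(C)C)CC[C@H]1[C@](C)(CCCO[Si](C)(C)C(C)(C)C)[C@@H](Br)CC[C@]12CO2
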